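**Retrosynthetic overview**

1. The benzotropolone is cut last: catechol ring B of (−)-epicatechin gallate 18 plus the 2,3,4-trihydroxyphenyl ring of flavan-3-ol 17, joined by a peroxidase with loss of CO2 (step 13). The drawn target carries the ungalloylated flavan on C7, next to the tropolone OH, which is what a 2′,3′,4′-triol (not a 3′,4′,5′-triol) delivers.
2. Ring C of 17 is not closed as a pyran. It comes from the cis-2-aryl-2,3-dihydrobenzofuran-3-ylmethyl acetate 13 by a 1,2-shift of ring-A carbon C4a from C3 to the exocyclic CH2 (future C4), with acetate returning at C3 (five → six, step 11).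
3. Enabling feature: the C4 methylene sits between the oxygen-bearing C3 and C4a of phloroglucinol ring A, and C4a has O1, O5 and O7 ortho, ortho and para to it, ideal for ipso bridging.
4. The five-membered skeleton is the easier one to build with stereocontrol: aryl diazoacetate 9 → cis-dihydrobenzofuran 10 by enantioselective carbenoid C–H insertion (step 8). 9 comes from lactone 5, which tells the three phloroglucinol oxygens apart, and benzylic alcohol 3.
5. Ring order: ring A and both B rings are bought; dihydrofuran ring (step 8) → ring C by enlargement (step 11) → tropolone ring (step 13).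

Key step: step 11

Remarks (assumptions):
- The constitution is taken exactly as drawn (flavan on C7 of the benzo[7]annulenone, a regioisomer of the tea pigment theaflavin 3′-gallate).
- The enantiomer of Rh2(PTTL)4 that gives the (2S,3R) ester 10 is used in step 8.
- Compounds 1, 4 and 18 are taken as catalogue compounds.

**Route**

Step 1
Reactants: 1 2,3,4-trihydroxybenzaldehyde
Product: 2 2,3,4-tris(benzyloxy)benzaldehyde
Conditions: BnBr, K2CO3, DMF, 60 °C
Reagents that add atoms: benzyl bromide, BrCc1ccccc1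
Why: Williamson ether synthesis on the three phenoxides; heating in DMF also alkylates the chelated 2-hydroxyl.

Step 2
Reactants: 2 2,3,4-tris(benzyloxy)benzaldehyde
Product: 3 [2,3,4-tris(benzyloxy)phenyl]methanol
Conditions: NaBH4, MeOH–THF, 0 °C
Reagents that add atoms: none
Why: Borohydride reduction of an aryl aldehyde to the primary benzylic alcohol.

Step 3
Reactants: 4 2-(2,4,6-trimethoxyphenyl)acetic acid
Product: 5 4,6-dihydroxy-1-benzofuran-2(3H)-one
Conditions: BBr3 (5 equiv), CH2Cl2, −78 → 25 °C; H2O; then TsOH (cat.), EtOAc, 50 °C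
Reagents that add atoms: none
Why: BBr3 ether cleavage followed by lactonisation of the 2-hydroxyphenylacetic acid; the lactone masks one ortho oxygen and leaves the other ortho and the para hydroxyl free.

Step 4
Reactants: 5 4,6-dihydroxy-1-benzofuran-2(3H)-one
Product: 6 4,6-bis(triisopropylsilyloxy)-1-benzofuran-2(3H)-one
Conditions: i-Pr3SiOTf (2.3 equiv), 2,6-lutidine, CH2Cl2, 0 °C
Reagents that add atoms: triisopropylsilyl trifluoromethanesulfonate, CC(C)[Si](OS(=O)(=O)C(F)(F)F)(C(C)C)C(C)C
Why: Phenol silylation; a silyl ether has no C–H on an atom next to oxygen for the later carbenoid to attack, and it keeps ring A electron-rich for step 11.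

Step 5
Reactants: 6 4,6-bis(triisopropylsilyloxy)-1-benzofuran-2(3H)-one
Product: 7 methyl 2-[2-hydroxy-4,6-bis(triisopropylsilyloxy)phenyl]acetate
Conditions: MeOH–THF, Et3N (0.2 equiv), 0 → 25 °C; AcOH quench
Reagents that add atoms: methanol, CO
Why: Base-catalysed transesterification of the activated aryl-ester lactone, as known for benzofuran-2(3H)-ones, frees only the former ring oxygen as a phenol.

Step 6
Reactants: 7 methyl 2-[2-hydroxy-4,6-bis(triisopropylsilyloxy)phenyl]acetate; 3 [2,3,4-tris(benzyloxy)phenyl]methanol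
Product: 8 methyl 2-[2-{[2,3,4-tris(benzyloxy)phenyl]methoxy}-4,6-bis(triisopropylsilyloxy)phenyl]acetate
Conditions: PPh3, diisopropyl azodicarboxylate, THF, 0 → 25 °C
Reagents that add atoms: none
Why: Mitsunobu etherification of a phenol with a primary benzylic alcohol; the neutral conditions avoid relactonisation and silyl loss.

Step 7
Reactants: 8 methyl 2-[2-{[2,3,4-tris(benzyloxy)phenyl]methoxy}-4,6-bis(triisopropylsilyloxy)phenyl]acetate
Product: 9 methyl 2-diazo-2-[2-{[2,3,4-tris(benzyloxy)phenyl]methoxy}-4,6-bis(triisopropylsilyloxy)phenyl]acetate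
Conditions: 4-acetamidobenzenesulfonyl azide, DBU, MeCN, 0 → 25 °C
Reagents that add atoms: 4-acetamidobenzenesulfonyl azide, CC(=O)Nc1ccc(cc1)S(=O)(=O)N=[N+]=[N-]
Why: Regitz diazo transfer to an aryl acetate gives the donor/acceptor diazo ester.

Step 8
Reactants: 9 methyl 2-diazo-2-[2-{[2,3,4-tris(benzyloxy)phenyl]methoxy}-4,6-bis(triisopropylsilyloxy)phenyl]acetate
Product: 10 methyl (2S,3R)-2-[2,3,4-tris(benzyloxy)phenyl]-4,6-bis(triisopropylsilyloxy)-2,3-dihydro-1-benzofuran-3-carboxylate (2,3-cis)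
Conditions: Rh2(PTTL)4 (PTTL = N-phthaloyl-tert-leucinate, 1 mol %, enantiomer chosen for the drawn configuration of 10), toluene, −60 °C
Reagents that add atoms: none
Why: Intramolecular 1,5 C–H insertion of the rhodium carbenoid into the benzylic ether C–H; the concerted insertion should give the cis ester kinetically, the chiral carboxylate ligands choose the carbenoid face and so set C2 (S) and C3 (R), and the silyl ether on the other ortho oxygen offers no competing C–H.

Step 9
Reactants: 10 methyl (2S,3R)-2-[2,3,4-tris(benzyloxy)phenyl]-4,6-bis(triisopropylsilyloxy)-2,3-dihydro-1-benzofuran-3-carboxylate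
Product: 11 {(2S,3S)-2-[2,3,4-tris(benzyloxy)phenyl]-4,6-bis(triisopropylsilyloxy)-2,3-dihydro-1-benzofuran-3-yl}methanol (2,3-cis)
Conditions: i-Bu2AlH (3 equiv), CH2Cl2, −78 °C; Rochelle salt work-up
Reagents that add atoms: none
Why: Non-basic hydride reduction of the ester at low temperature, so the base-labile cis C3 centre is not epimerised.

Step 10
Reactants: 11 {(2S,3S)-2-[2,3,4-tris(benzyloxy)phenyl]-4,6-bis(triisopropylsilyloxy)-2,3-dihydro-1-benzofuran-3-yl}methanol
Product: 13 {(2S,3S)-2-(2,3,4-triacetoxyphenyl)-4,6-bis(triisopropylsilyloxy)-2,3-dihydro-1-benzofuran-3-yl}methyl acetate, via debenzylated tetraol 12 (not isolated)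
Conditions: H2 (1 atm), Pd(OH)2/C, EtOAc–THF, 25 °C; filter under argon; Ac2O, pyridine, DMAP (cat.), 0 °C
Reagents that add atoms: acetic anhydride, CC(=O)OC(C)=O
Why: Hydrogenolysis of the benzyl ethers and immediate peracetylation; the three aryl acetates make ring B electron-poor so that the benzylic C2–O1 bond cannot ionise in step 11, and the primary acetate is the group that will migrate.

Step 11
Reactants: 13 {(2S,3S)-2-(2,3,4-triacetoxyphenyl)-4,6-bis(triisopropylsilyloxy)-2,3-dihydro-1-benzofuran-3-yl}methyl acetate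
Product: 15 (2R,3R)-2-(2,3,4-triacetoxyphenyl)-5,7-bis(triisopropylsilyloxy)chroman-3-yl acetate (2,3-cis), via phenonium triflate 14 (not isolated)
Conditions: Me3SiOTf (0.15 equiv), 2,6-di-tert-butyl-4-methylpyridine (0.3 equiv), CH2Cl2 (0.01 M), −40 → 0 °C; Et3N quench
Reagents that add atoms: none
Why: Proposed new method: silylation of the primary acetate carbonyl by Me3SiOTf turns it into a nucleofuge that leaves with backside help from C4a of ring A to give the spiro-cyclopropyl (phenonium) cation 14, to which acetate (as Me3SiOAc) returns either at the CH2 carbon (degenerate, back to 13) or at C3 anti to the departing C4a, which cuts the C3–C4a bond and gives the chroman 3-acetate; the closest known reaction types are phenonium 1,2-aryl shifts with ion-pair return in β-arylalkyl ester solvolysis, the prolinol-to-3-hydroxypiperidine ring expansion through an aziridinium ion with a trifluoroacetate shuttle under thermodynamic control, and Me3SiOTf activation of glycosyl acetates. No ring is closed in the usual sense: the transient cyclopropane forms by 3-exo-tet ipso attack and ring C arises when the fusion bond of the 2-oxabicyclo[3.1.0]hexane unit breaks (five → six). C2 is not touched and C3 is inverted, with acetate entering on the face the CH2 group has left, so the cis relation set in step 8 is copied into the 2,3-cis (2R,3R) flavan. The step must overcome a kinetic bias, because such a fused phenonium is expected to open faster at the exocyclic CH2 (the bond better aligned with the dienyl π system, as in spirocyclopropylcyclohexadienone alkylating agents); it is therefore run under thermodynamic control with acetate as the only nucleophile, and the change from a primary to a secondary ester plus relief of the eclipsed cis-2,3 strain on the five-membered ring (estimated at several kcal/mol) should pull the equilibrium to 15, whose re-ionisation is the slow direction. Ring B is switched off as its triacetate so that C2–O1 and the B-ring carbons stay spectators, and the hindered pyridine removes adventitious TfOH that would promote elimination.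

Step 12
Reactants: 15 (2R,3R)-2-(2,3,4-triacetoxyphenyl)-5,7-bis(triisopropylsilyloxy)chroman-3-yl acetate
Product: 17 (2R,3R)-2-(2,3,4-trihydroxyphenyl)chromane-3,5,7-triol, via desilylated tetraacetate 16 (not isolated)
Conditions: Bu4NF, AcOH, THF, 0 °C; then K2CO3 (cat.), MeOH, 0 °C, argon; acidic resin quench
Reagents that add atoms: none
Why: Buffered fluoride desilylation followed by Zemplén-type transesterification; cold, brief, oxygen-free base should keep the 2′,4′-dihydroxybenzylic ether from epimerising at C2 through a quinone methide.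

Step 13
Reactants: 17 (2R,3R)-2-(2,3,4-trihydroxyphenyl)chromane-3,5,7-triol; 18 (−)-epicatechin 3-O-gallate
Product: 20 target CNP0217128.1, via epicatechin gallate ortho-quinone 19 (not isolated)
Conditions: horseradish peroxidase, H2O2 (3 % aq., in portions), acetone–citrate/phosphate buffer pH 5.0 (1:10), 25 °C
Reagents that add atoms: none
Why: Peroxidase-mediated benzotropolone formation (purpurogallin-type condensation), known for epicatechin gallate with epigallocatechin: quinone 19 is attacked by C5′ of the pyrogallol ring of 17 (para to 2′-OH, ortho to 4′-OH), the adduct is re-oxidised, C5′ of the catechol adds to the C3′ carbonyl and the bridging C4′ leaves as CO2, which puts the flavan of 17 on C7 beside the tropolone hydroxyl; no stereocentre is formed or touched.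

**Compound list**

1 | 2,3,4-trihydroxybenzaldehyde | O=Cc1ccc(O)c(O)c1O | starting material
2 | 2,3,4-tris(benzyloxy)benzaldehyde | O=Cc1ccc(OCc2ccccc2)c(OCc2ccccc2)c1OCc1ccccc1 | intermediate
3 | [2,3,4-tris(benzyloxy)phenyl]methanol | OCc1ccc(OCc2ccccc2)c(OCc2ccccc2)c1OCc1ccccc1 | intermediate
4 | 2-(2,4,6-trimethoxyphenyl)acetic acid | COc1cc(OC)c(CC(=O)O)c(OC)c1 | starting material
5 | 4,6-dihydroxy-1-benzofuran-2(3H)-one | O=C1Cc2c(O)cc(O)cc2O1 | intermediate
6 | 4,6-bis(triisopropylsilyloxy)-1-benzofuran-2(3H)-one | O=C1Cc2c(O[Si](C(C)C)(C(C)C)C(C)C)cc(O[Si](C(C)C)(C(C)C)C(C)C)cc2O1 | intermediate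
7 | methyl 2-[2-hydroxy-4,6-bis(triisopropylsilyloxy)phenyl]acetate | COC(=O)Cc1c(O)cc(O[Si](C(C)C)(C(C)C)C(C)C)cc1O[Si](C(C)C)(C(C)C)C(C)C | intermediate
8 | methyl 2-[2-{[2,3,4-tris(benzyloxy)phenyl]methoxy}-4,6-bis(triisopropylsilyloxy)phenyl]acetate | COC(=O)Cc1c(OCc2ccc(OCc3ccccc3)c(OCc3ccccc3)c2OCc2ccccc2)cc(O[Si](C(C)C)(C(C)C)C(C)C)cc1O[Si](C(C)C)(C(C)C)C(C)C | intermediate
9 | methyl 2-diazo-2-[2-{[2,3,4-tris(benzyloxy)phenyl]methoxy}-4,6-bis(triisopropylsilyloxy)phenyl]acetate | COC(=O)C(=[N+]=[N-])c1c(OCc2ccc(OCc3ccccc3)c(OCc3ccccc3)c2OCc2ccccc2)cc(O[Si](C(C)C)(C(C)C)C(C)C)cc1O[Si](C(C)C)(C(C)C)C(C)C | intermediate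
10 | methyl (2S,3R)-2-[2,3,4-tris(benzyloxy)phenyl]-4,6-bis(triisopropylsilyloxy)-2,3-dihydro-1-benzofuran-3-carboxylate (cis) | C(c1ccccc1)Oc1ccc([C@H]2Oc3cc(O[Si](C(C)C)(C(C)C)C(C)C)cc(O[Si](C(C)C)(C(C)C)C(C)C)c3[C@H]2C(=O)OC)c(OCc2ccccc2)c1OCc1ccccc1 | intermediate
11 | {(2S,3S)-2-[2,3,4-tris(benzyloxy)phenyl]-4,6-bis(triisopropylsilyloxy)-2,3-dihydro-1-benzofuran-3-yl}methanol (cis) | C(c1ccccc1)Oc1ccc([C@H]2Oc3cc(O[Si](C(C)C)(C(C)C)C(C)C)cc(O[Si](C(C)C)(C(C)C)C(C)C)c3[C@H]2CO)c(OCc2ccccc2)c1OCc1ccccc1 | intermediate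
12 | 4-[(2S,3S)-3-(hydroxymethyl)-4,6-bis(triisopropylsilyloxy)-2,3-dihydro-1-benzofuran-2-yl]benzene-1,2,3-triol | Oc1ccc([C@H]2Oc3cc(O[Si](C(C)C)(C(C)C)C(C)C)cc(O[Si](C(C)C)(C(C)C)C(C)C)c3[C@H]2CO)c(O)c1O | intermediate (not isolated)
13 | {(2S,3S)-2-(2,3,4-triacetoxyphenyl)-4,6-bis(triisopropylsilyloxy)-2,3-dihydro-1-benzofuran-3-yl}methyl acetate | CC(=O)Oc1ccc([C@H]2Oc3cc(O[Si](C(C)C)(C(C)C)C(C)C)cc(O[Si](C(C)C)(C(C)C)C(C)C)c3[C@H]2COC(C)=O)c(OC(C)=O)c1OC(C)=O | intermediate
14 | phenonium ion (spiro-cyclopropane on the ring-A arenium, drawn as its O1 oxocarbenium form) as triflate | CC(=O)Oc1ccc([C@H]2[O+]=C3C=C(O[Si](C(C)C)(C(C)C)C(C)C)C=C(O[Si](C(C)C)(C(C)C)C(C)C)[C@@]34C[C@@H]24)c(OC(C)=O)c1OC(C)=O.[O-]S(=O)(=O)C(F)(F)F | intermediate (not isolated)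
15 | (2R,3R)-2-(2,3,4-triacetoxyphenyl)-5,7-bis(triisopropylsilyloxy)chroman-3-yl acetate (2,3-cis) | CC(=O)Oc1ccc([C@H]2Oc3cc(O[Si](C(C)C)(C(C)C)C(C)C)cc(O[Si](C(C)C)(C(C)C)C(C)C)c3C[C@H]2OC(C)=O)c(OC(C)=O)c1OC(C)=O | intermediate
16 | (2R,3R)-2-(2,3,4-triacetoxyphenyl)-5,7-dihydroxychroman-3-yl acetate | CC(=O)Oc1ccc([C@H]2Oc3cc(O)cc(O)c3C[C@H]2OC(C)=O)c(OC(C)=O)c1OC(C)=O | intermediate (not isolated)
17 | (2R,3R)-2-(2,3,4-trihydroxyphenyl)chromane-3,5,7-triol | Oc1ccc([C@H]2Oc3cc(O)cc(O)c3C[C@H]2O)c(O)c1O | intermediate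
18 | (−)-epicatechin 3-O-gallate, (2R,3R) | O=C(O[C@@H]1Cc2c(O)cc(O)cc2O[C@@H]1c1ccc(O)c(O)c1)c1cc(O)c(O)c(O)c1 | starting material
19 | ortho-quinone of epicatechin gallate | O=C(O[C@@H]1Cc2c(O)cc(O)cc2O[C@@H]1C1=CC(=O)C(=O)C=C1)c1cc(O)c(O)c(O)c1 | intermediate (not isolated)
20 | target CNP0217128.1: (2R,3R)-5,7-dihydroxy-2-{3,4,6-trihydroxy-5-oxo-7-[(2R,3R)-3,5,7-trihydroxychroman-2-yl]-5H-benzo[7]annulen-1-yl}chroman-3-yl 3,4,5-trihydroxybenzoate | O=C(O[C@@H]1Cc2c(O)cc(O)cc2O[C@@H]1c1cc(O)c(O)c2c(=O)c(O)c([C@H]3Oc4cc(O)cc(O)c4C[C@H]3O)ccc12)c1cc(O)c(O)c(O)c1 | target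

**Count and risks**

Total steps: 13. Longest linear sequence: 11 (steps 3–13, from 4).

Steps most likely to fail:

1. Step 11 (Proposed new method). The cation may lose a proton or suffer a hydride shift during the many unproductive ionisation–return cycles at the CH2 carbon, or acetate may fail to return at C3 at a useful rate. Fallback with known chemistry, setting out from 10 and coming back at 15: the regiochemistry is imposed by an oxygen on C3. The enolate of 10 (KN(SiMe3)2, THF, −78 °C) is hydroxylated with 2-(phenylsulfonyl)-3-phenyloxaziridine anti to the 2-aryl group to give the α-hydroxy ester methyl (2R,3S)-3-hydroxy-2-[2,3,4-tris(benzyloxy)phenyl]-4,6-bis(triisopropylsilyloxy)-2,3-dihydro-1-benzofuran-3-carboxylate F1. LiAlH4 (THF, 0 °C) gives the diol (2R,3R)-3-(hydroxymethyl)-2-[2,3,4-tris(benzyloxy)phenyl]-4,6-bis(triisopropylsilyloxy)-2,3-dihydro-1-benzofuran-3-ol F2. TsCl in pyridine (0 °C) sulfonylates only the primary hydroxyl to the monotosylate F3, which is not isolated: the tertiary hydroxyl drives the 1,2-shift of C4a onto the CH2 carbon as tosylate leaves (semipinacol, Tiffeneau–Demjanov-type ring enlargement, made irreversible by carbonyl formation) and gives the flavan-3-one (2R)-2-[2,3,4-tris(benzyloxy)phenyl]-5,7-bis(triisopropylsilyloxy)chroman-3-one F4. LiBH(s-Bu)3 (THF, −78 °C) adds hydride anti to the 2-aryl group to give the 2,3-cis alcohol (2R,3R)-2-[2,3,4-tris(benzyloxy)phenyl]-5,7-bis(triisopropylsilyloxy)chroman-3-ol F5. Hydrogenolysis as in step 10 gives the phenol (2R,3R)-2-(2,3,4-trihydroxyphenyl)-5,7-bis(triisopropylsilyloxy)chroman-3-ol F6, not isolated, and peracetylation returns to 15.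

2. Step 8. Facial (enantio) selectivity and cis selectivity may erode because the di-ortho-substituted aryl ring is twisted out of conjugation with the carbenoid. Fallback, setting out from 9 and coming back at 10: catalyst control is given up for resolution. Achiral Rh2(OAc)4 (CH2Cl2, 0 °C) should give the racemic cis ester, that is 10 together with its enantiomer methyl (2R,3S)-2-[2,3,4-tris(benzyloxy)phenyl]-4,6-bis(triisopropylsilyloxy)-2,3-dihydro-1-benzofuran-3-carboxylate F7. Preparative chromatography on a chiral stationary phase (supercritical CO2/2-propanol, amylose tris(3,5-dimethylphenylcarbamate)) separates the two, and the route continues from 10.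

3. Step 13. The peroxidase also oxidises the pyrogallol partner 17, so redox exchange, self-coupling and over-oxidation may outrun addition of 17 to quinone 19, and the 17-derived half may epimerise at C2 through a quinone methide. Fallback, setting out from 18 and 17 and coming back at 20: the one-pot co-oxidation is replaced by a sequential union. Quinone 19 is generated alone from 18 with an immobilised catechol oxidase (mushroom tyrosinase, a dicopper enzyme that accepts the catechol but not pyrogallol-type rings, O2, pH 5.5, 4 °C). The enzyme is filtered off and the quinone solution is added slowly to excess 17 under argon, so that 17 meets no oxidant before the C–C bond exists; brief aeration then completes the oxidative decarboxylation to 20. No new compound is made (F0).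

Further compounds
F1 | step 11 | methyl (2R,3S)-3-hydroxy-2-[2,3,4-tris(benzyloxy)phenyl]-4,6-bis(triisopropylsilyloxy)-2,3-dihydro-1-benzofuran-3-carboxylate | C(c1ccccc1)Oc1ccc([C@H]2Oc3cc(O[Si](C(C)C)(C(C)C)C(C)C)cc(O[Si](C(C)C)(C(C)C)C(C)C)c3[C@@]2(O)C(=O)OC)c(OCc2ccccc2)c1OCc1ccccc1
F2 | step 11 | (2R,3R)-3-(hydroxymethyl)-2-[2,3,4-tris(benzyloxy)phenyl]-4,6-bis(triisopropylsilyloxy)-2,3-dihydro-1-benzofuran-3-ol | C(c1ccccc1)Oc1ccc([C@H]2Oc3cc(O[Si](C(C)C)(C(C)C)C(C)C)cc(O[Si](C(C)C)(C(C)C)C(C)C)c3[C@@]2(O)CO)c(OCc2ccccc2)c1OCc1ccccc1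
F3 | step 11 | {(2R,3R)-3-hydroxy-2-[2,3,4-tris(benzyloxy)phenyl]-4,6-bis(triisopropylsilyloxy)-2,3-dihydro-1-benzofuran-3-yl}methyl 4-methylbenzenesulfonate | C(c1ccccc1)Oc1ccc([C@H]2Oc3cc(O[Si](C(C)C)(C(C)C)C(C)C)cc(O[Si](C(C)C)(C(C)C)C(C)C)c3[C@@]2(O)COS(=O)(=O)c2ccc(C)cc2)c(OCc2ccccc2)c1OCc1ccccc1
F4 | step 11 | (2R)-2-[2,3,4-tris(benzyloxy)phenyl]-5,7-bis(triisopropylsilyloxy)chroman-3-one | C(c1ccccc1)Oc1ccc([C@H]2Oc3cc(O[Si](C(C)C)(C(C)C)C(C)C)cc(O[Si](C(C)C)(C(C)C)C(C)C)c3CC2=O)c(OCc2ccccc2)c1OCc1ccccc1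
F5 | step 11 | (2R,3R)-2-[2,3,4-tris(benzyloxy)phenyl]-5,7-bis(triisopropylsilyloxy)chroman-3-ol | C(c1ccccc1)Oc1ccc([C@H]2Oc3cc(O[Si](C(C)C)(C(C)C)C(C)C)cc(O[Si](C(C)C)(C(C)C)C(C)C)c3C[C@H]2O)c(OCc2ccccc2)c1OCc1ccccc1
F6 | step 11 | (2R,3R)-2-(2,3,4-trihydroxyphenyl)-5,7-bis(triisopropylsilyloxy)chroman-3-ol | Oc1ccc([C@H]2Oc3cc(O[Si](C(C)C)(C(C)C)C(C)C)cc(O[Si](C(C)C)(C(C)C)C(C)C)c3C[C@H]2O)c(O)c1O
F7 | step 8 | methyl (2R,3S)-2-[2,3,4-tris(benzyloxy)phenyl]-4,6-bis(triisopropylsilyloxy)-2,3-dihydro-1-benzofuran-3-carboxylate | C(c1ccccc1)Oc1ccc([C@@H]2Oc3cc(O[Si](C(C)C)(C(C)C)C(C)C)cc(O[Si](C(C)C)(C(C)C)C(C)C)c3[C@@H]2C(=O)OC)c(OCc2ccccc2)c1OCc1ccccc1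
F0 | step 13 | none | none
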